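The plan rests on cutting ring A and the dihydrofuran ring together, at C3a–C7a and C6–C7, which leads back to a 2,4-disubstituted furan joined through C3–C2–O1 to a terminal ynol ether. The feature exploited is the vicinal oxygenation of ring A, O1 on C7a beside the oxygen on C7: the alkyne carbon already bound to O1 becomes C7a, and the furan oxygen moves to the terminal alkyne carbon, which becomes C7. A single gold-catalysed isomerisation thus closes both rings. The precursor is the (1R,2S) ethynyl ether of an Evans syn-aldol-derived alcohol, with both primary hydroxyls as triisopropylsilyl ethers, chosen to resist 1,5-silyl shift and adventitious acid.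

Key step: step 9

Remark: methyl 5-bromofuran-3-carboxylate 1 and the zinc reagent 2 are taken as catalogue items (1 is otherwise one bromination away from methyl furan-3-carboxylate).

Step 1
Reactants: 1 methyl 5-bromofuran-3-carboxylate; 2 (2-tert-butoxy-2-oxoethyl)zinc bromide
Product: 3 tert-butyl 2-[4-(methoxycarbonyl)furan-2-yl]acetate
Conditions: Pd2(dba)3 (1 mol%), XPhos (4 mol%), THF, 50 °C
Reagents that add atoms: none
Why: Negishi-type cross-coupling of a Reformatsky zinc enolate (palladium-catalysed ester α-arylation), in which zerovalent palladium inserts readily into the C–Br bond of the electron-poor 2-bromofuran and the soft zinc enolate is inert towards the methyl ester.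

Step 2
Reactants: 3 tert-butyl 2-[4-(methoxycarbonyl)furan-2-yl]acetate
Product: 4 2-[4-(methoxycarbonyl)furan-2-yl]acetic acid
Conditions: TFA, CH2Cl2, 0 °C → rt
Reagents that add atoms: none
Why: Acid-mediated tert-butyl ester cleavage by E1 loss of isobutene, selective over the methyl ester, on a furan that the ester group deactivates enough to tolerate the acid.

Step 3
Reactants: 4 2-[4-(methoxycarbonyl)furan-2-yl]acetic acid; 5 (R)-4-benzyloxazolidin-2-one
Product: 7 (R)-4-benzyl-3-{2-[4-(methoxycarbonyl)furan-2-yl]acetyl}oxazolidin-2-one, via mixed pivalic anhydride 6 (not isolated)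
Conditions: PivCl, Et3N, THF, −20 °C; then 5, LiCl, rt
Reagents that add atoms: none
Why: N-acylation of the oxazolidinone by the mixed anhydride method with LiCl/Et3N, which needs no strong base and so avoids ketene formation or self-condensation of the acidic furylacetyl unit.

Step 4
Reactants: 7 (R)-4-benzyl-3-{2-[4-(methoxycarbonyl)furan-2-yl]acetyl}oxazolidin-2-one; 8 3,4-dimethoxybenzaldehyde
Product: 10 (R)-4-benzyl-3-[(2S,3R)-3-(3,4-dimethoxyphenyl)-3-hydroxy-2-[4-(methoxycarbonyl)furan-2-yl]propanoyl]oxazolidin-2-one, via dibutylboron Z-enolate 9 (not isolated)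
Conditions: Bu2BOTf, iPr2NEt, CH2Cl2, 0 °C; then 8, −78 → 0 °C; pH 7 buffer, MeOH, 30% H2O2, 0 °C
Reagents that add atoms: none
Why: Evans syn-aldol reaction, in which soft enolisation gives the Z boron enolate and this adds to the aldehyde through a Zimmerman–Traxler chair where the (R)-benzyl group of the dipole-opposed auxiliary blocks one enolate face, setting both new centres together as the (2S,3R) syn pair that maps onto C3 (S) and C2 (R) of the target.

Step 5
Reactants: 10 (R)-4-benzyl-3-[(2S,3R)-3-(3,4-dimethoxyphenyl)-3-hydroxy-2-[4-(methoxycarbonyl)furan-2-yl]propanoyl]oxazolidin-2-one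
Product: 11 (1R,2S)-1-(3,4-dimethoxyphenyl)-2-[4-(hydroxymethyl)furan-2-yl]propane-1,3-diol
Conditions: LiBH4 (4 equiv), MeOH (4 equiv), THF, 0 °C → 45 °C
Reagents that add atoms: none
Why: Hydride reduction (LiBH4–MeOH) should cleave the imide to the primary alcohol at 0 °C, which removes the only epimerisable centre before warming completes reduction of the furoate ester, and the auxiliary is released intact.

Step 6
Reactants: 11 (1R,2S)-1-(3,4-dimethoxyphenyl)-2-[4-(hydroxymethyl)furan-2-yl]propane-1,3-diol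
Product: 12 (1R,2S)-1-(3,4-dimethoxyphenyl)-3-(triisopropylsilyloxy)-2-[4-(triisopropylsilyloxymethyl)furan-2-yl]propan-1-ol
Conditions: TIPSCl (2.2 equiv), imidazole, DMF, 0 °C → rt
Reagents that add atoms: triisopropylsilyl chloride, CC(C)[Si](Cl)(C(C)C)C(C)C
Why: Sterically controlled silyl ether formation, in which the bulky chlorosilane reacts with the two primary hydroxyls and leaves the hindered secondary benzylic hydroxyl, the future O1, free.

Step 7
Reactants: 12 (1R,2S)-1-(3,4-dimethoxyphenyl)-3-(triisopropylsilyloxy)-2-[4-(triisopropylsilyloxymethyl)furan-2-yl]propan-1-ol; 13 trichloroethylene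
Product: 15 (1R,2S)-1-(3,4-dimethoxyphenyl)-3-(triisopropylsilyloxy)-2-[4-(triisopropylsilyloxymethyl)furan-2-yl]propyl (E)-1,2-dichlorovinyl ether, via potassium alkoxide 14 (not isolated)
Conditions: KH, THF, 0 °C; then ClCH=CCl2, −50 °C → rt
Reagents that add atoms: none
Why: Dichlorovinyl ether synthesis by anti addition of the alkoxide to dichloroacetylene generated in situ from trichloroethylene, which leaves the carbinol C–O bond and hence the configuration untouched, while the triisopropylsilyl ether is slow to migrate onto the neighbouring alkoxide.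

Step 8
Reactants: 15 (1R,2S)-1-(3,4-dimethoxyphenyl)-3-(triisopropylsilyloxy)-2-[4-(triisopropylsilyloxymethyl)furan-2-yl]propyl (E)-1,2-dichlorovinyl ether
Product: 18 (1R,2S)-1-(3,4-dimethoxyphenyl)-3-(triisopropylsilyloxy)-2-[4-(triisopropylsilyloxymethyl)furan-2-yl]propyl ethynyl ether, via chloroethynyl ether 16 (not isolated), via lithium alkynyl ether 17 (not isolated)
Conditions: n-BuLi (2.2 equiv), THF, −78 → −40 °C; MeOH, −78 °C
Reagents that add atoms: none
Why: Base-induced β-elimination of HCl followed by chlorine–lithium exchange (alkynyl ether synthesis from a dichlorovinyl ether) gives the lithium acetylide, which methanol protonates, and the terminal ynol ether is kept cold and used at once because benzylic alkynyl ethers rearrange on warming.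

Step 9
Reactants: 18 (1R,2S)-1-(3,4-dimethoxyphenyl)-3-(triisopropylsilyloxy)-2-[4-(triisopropylsilyloxymethyl)furan-2-yl]propyl ethynyl ether
Product: 19 (2R,3S)-2-(3,4-dimethoxyphenyl)-3,5-bis(triisopropylsilyloxymethyl)-2,3-dihydrobenzofuran-7-ol
Conditions: (IPr)AuNTf2 (5 mol%; IPr = 1,3-bis(2,6-diisopropylphenyl)imidazol-2-ylidene), 4 Å MS, CH2Cl2, −20 → 0 °C
Reagents that add atoms: none
Why: Proposed new method: π-activation by monovalent gold turns the ynol ether into a ketene-oxonium-like electrophile whose O1-bearing carbon is attacked by furan C2, giving a cyclopropyl gold carbene that opens the furan to a dienal carbene, recloses through the carbonyl oxygen to an oxepine/arene oxide and opens the epoxide to the C7 phenol; the closest known reaction type is the gold-catalysed intramolecular furan–alkyne phenol synthesis on unbranched three-atom tethers, and what is new is the secondary benzylic ynol ether. The dihydrofuran ring closes by 5-exo-dig attack that forms C3a–C7a, and ring A closes by 6π electrocyclisation of the oxepine to the arene oxide, which forms C6–C7. No stereocentre is created; the two existing centres lie in the tether and keep their configuration as long as the benzylic C–O bond does not ionise. The step needs attack at the internal alkyne carbon, furan attack faster than ionisation or [3,3] shift of the benzylic alkynyl ether, and epoxide opening towards the C7 hydroxyl: the oxygen donor polarises the alkyne towards its internal carbon, a five-membered transition state with a nucleophilic alkyl-substituted furan and a weakly Lewis acidic NHC–gold cation at low temperature favours cyclisation, and the O1 lone pair stabilises the cation formed when the C6–O bond breaks.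

Step 10
Reactants: 19 (2R,3S)-2-(3,4-dimethoxyphenyl)-3,5-bis(triisopropylsilyloxymethyl)-2,3-dihydrobenzofuran-7-ol
Product: 20 (2R,3S)-2-(3,4-dimethoxyphenyl)-7-methoxy-3,5-bis(triisopropylsilyloxymethyl)-2,3-dihydrobenzofuran
Conditions: MeI, K2CO3, acetone, rt
Reagents that add atoms: iodomethane, CI
Why: Williamson O-methylation of the only acidic hydroxyl, with a carbonate base too weak to affect the silyl ethers or the C2/C3 centres.

Step 11
Reactants: 20 (2R,3S)-2-(3,4-dimethoxyphenyl)-7-methoxy-3,5-bis(triisopropylsilyloxymethyl)-2,3-dihydrobenzofuran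
Product: 21 [(2R,3S)-2-(3,4-dimethoxyphenyl)-7-methoxy-2,3-dihydrobenzofuran-3,5-diyl]dimethanol
Conditions: TBAF, THF, rt
Reagents that add atoms: none
Why: Fluoride-mediated cleavage of both silyl ethers, driven by Si–F bond formation, in a molecule with no other fluoride- or base-labile group.

Step 12
Reactants: 21 [(2R,3S)-2-(3,4-dimethoxyphenyl)-7-methoxy-2,3-dihydrobenzofuran-3,5-diyl]dimethanol
Product: 22 (2R,3S)-2-(3,4-dimethoxyphenyl)-3-(hydroxymethyl)-7-methoxy-2,3-dihydrobenzofuran-5-carbaldehyde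
Conditions: MnO2, CH2Cl2, rt
Reagents that add atoms: none
Why: Chemoselective MnO2 oxidation, in which the surface oxidant dehydrogenates the electron-rich benzylic alcohol on C5 and leaves the saturated primary alcohol on C3 untouched.

Step 13
Reactants: 22 (2R,3S)-2-(3,4-dimethoxyphenyl)-3-(hydroxymethyl)-7-methoxy-2,3-dihydrobenzofuran-5-carbaldehyde
Product: 23 4-O-methylbalanophonin, (E)-3-[(2R,3S)-2-(3,4-dimethoxyphenyl)-3-(hydroxymethyl)-7-methoxy-2,3-dihydrobenzofuran-5-yl]prop-2-enal
Conditions: Ph3P=CHCHO (1.2 equiv), toluene, 80 °C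
Reagents that add atoms: (triphenylphosphoranylidene)acetaldehyde, O=CC=P(c1ccccc1)(c1ccccc1)c1ccccc1
Why: Wittig olefination with a stabilised formyl ylide, E-selective through reversible oxaphosphetane formation, with a non-basic ylide that tolerates the free hydroxyl and the C2/C3 centres and a small excess that limits a second homologation.

Compound list
1 | methyl 5-bromofuran-3-carboxylate | COC(=O)c1coc(Br)c1 | starting material
2 | (2-tert-butoxy-2-oxoethyl)zinc bromide | CC(C)(C)OC(=O)C[Zn]Br | starting material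
3 | tert-butyl 2-[4-(methoxycarbonyl)furan-2-yl]acetate | COC(=O)c1coc(CC(=O)OC(C)(C)C)c1 | intermediate
4 | 2-[4-(methoxycarbonyl)furan-2-yl]acetic acid | COC(=O)c1coc(CC(=O)O)c1 | intermediate
5 | (R)-4-benzyloxazolidin-2-one | O=C1N[C@H](Cc2ccccc2)CO1 | starting material
6 | 2-[4-(methoxycarbonyl)furan-2-yl]acetic pivalic anhydride | COC(=O)c1coc(CC(=O)OC(=O)C(C)(C)C)c1 | intermediate
7 | (R)-4-benzyl-3-{2-[4-(methoxycarbonyl)furan-2-yl]acetyl}oxazolidin-2-one | COC(=O)c1coc(CC(=O)N2[C@H](Cc3ccccc3)COC2=O)c1 | intermediate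
8 | 3,4-dimethoxybenzaldehyde | COc1ccc(C=O)cc1OC | starting material
9 | dibutylboron Z-enolate of 7 | COC(=O)c1coc(/C=C(\OB(CCCC)CCCC)N2[C@H](Cc3ccccc3)COC2=O)c1 | intermediate
10 | (R)-4-benzyl-3-[(2S,3R)-3-(3,4-dimethoxyphenyl)-3-hydroxy-2-[4-(methoxycarbonyl)furan-2-yl]propanoyl]oxazolidin-2-one | COc1ccc([C@H](O)[C@H](C(=O)N2[C@H](Cc3ccccc3)COC2=O)c4cc(C(=O)OC)co4)cc1OC | intermediate
11 | (1R,2S)-1-(3,4-dimethoxyphenyl)-2-[4-(hydroxymethyl)furan-2-yl]propane-1,3-diol | COc1ccc([C@H](O)[C@H](CO)c2cc(CO)co2)cc1OC | intermediate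
12 | (1R,2S)-1-(3,4-dimethoxyphenyl)-3-(triisopropylsilyloxy)-2-[4-(triisopropylsilyloxymethyl)furan-2-yl]propan-1-ol | COc1ccc([C@H](O)[C@H](CO[Si](C(C)C)(C(C)C)C(C)C)c2cc(CO[Si](C(C)C)(C(C)C)C(C)C)co2)cc1OC | intermediate
13 | trichloroethylene | ClC=C(Cl)Cl | starting material
14 | potassium alkoxide of 12 | COc1ccc([C@H]([O-])[C@H](CO[Si](C(C)C)(C(C)C)C(C)C)c2cc(CO[Si](C(C)C)(C(C)C)C(C)C)co2)cc1OC.[K+] | intermediate
15 | (1R,2S)-1-(3,4-dimethoxyphenyl)-3-(triisopropylsilyloxy)-2-[4-(triisopropylsilyloxymethyl)furan-2-yl]propyl (E)-1,2-dichlorovinyl ether | COc1ccc([C@H](O/C(Cl)=C\Cl)[C@H](CO[Si](C(C)C)(C(C)C)C(C)C)c2cc(CO[Si](C(C)C)(C(C)C)C(C)C)co2)cc1OC | intermediate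
16 | (1R,2S)-1-(3,4-dimethoxyphenyl)-3-(triisopropylsilyloxy)-2-[4-(triisopropylsilyloxymethyl)furan-2-yl]propyl chloroethynyl ether | COc1ccc([C@H](OC#CCl)[C@H](CO[Si](C(C)C)(C(C)C)C(C)C)c2cc(CO[Si](C(C)C)(C(C)C)C(C)C)co2)cc1OC | intermediate
17 | lithium acetylide of 18 (lithium alkynyl ether) | COc1ccc([C@H](OC#C[Li])[C@H](CO[Si](C(C)C)(C(C)C)C(C)C)c2cc(CO[Si](C(C)C)(C(C)C)C(C)C)co2)cc1OC | intermediate
18 | (1R,2S)-1-(3,4-dimethoxyphenyl)-3-(triisopropylsilyloxy)-2-[4-(triisopropylsilyloxymethyl)furan-2-yl]propyl ethynyl ether | COc1ccc([C@H](OC#C)[C@H](CO[Si](C(C)C)(C(C)C)C(C)C)c2cc(CO[Si](C(C)C)(C(C)C)C(C)C)co2)cc1OC | intermediate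
19 | (2R,3S)-2-(3,4-dimethoxyphenyl)-3,5-bis(triisopropylsilyloxymethyl)-2,3-dihydrobenzofuran-7-ol | COc1ccc([C@@H]2Oc3c(O)cc(CO[Si](C(C)C)(C(C)C)C(C)C)cc3[C@H]2CO[Si](C(C)C)(C(C)C)C(C)C)cc1OC | intermediate
20 | (2R,3S)-2-(3,4-dimethoxyphenyl)-7-methoxy-3,5-bis(triisopropylsilyloxymethyl)-2,3-dihydrobenzofuran | COc1ccc([C@@H]2Oc3c(OC)cc(CO[Si](C(C)C)(C(C)C)C(C)C)cc3[C@H]2CO[Si](C(C)C)(C(C)C)C(C)C)cc1OC | intermediate
21 | [(2R,3S)-2-(3,4-dimethoxyphenyl)-7-methoxy-2,3-dihydrobenzofuran-3,5-diyl]dimethanol | COc1ccc([C@@H]2Oc3c(OC)cc(CO)cc3[C@H]2CO)cc1OC | intermediate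
22 | (2R,3S)-2-(3,4-dimethoxyphenyl)-3-(hydroxymethyl)-7-methoxy-2,3-dihydrobenzofuran-5-carbaldehyde | COc1ccc([C@@H]2Oc3c(OC)cc(C=O)cc3[C@H]2CO)cc1OC | intermediate
23 | 4-O-methylbalanophonin, (E)-3-[(2R,3S)-2-(3,4-dimethoxyphenyl)-3-(hydroxymethyl)-7-methoxy-2,3-dihydrobenzofuran-5-yl]prop-2-enal | COc1ccc([C@@H]2Oc3c(OC)cc(/C=C/C=O)cc3[C@H]2CO)cc1OC | target

Total step count: 13. Longest linear sequence: 13 steps (1 → 23).

Steps most likely to fail

Step 9 (gold-catalysed benzannulation). What may go wrong: the gold-activated benzylic C–O bond ionises, or the alkynyl ether undergoes a sigmatropic shift, before the furan attacks. The result would be loss of the C2 configuration or fragmentation; hydration of the ynol ether by trace water is a further risk. The fallback uses known chemistry and buys ring A as an arene instead of building it; it sets out from 8 (with auxiliary 5) and comes back at 22. Commercial 5-bromovanillin (COc1cc(C=O)cc(Br)c1O) is protected with MOMCl/iPr2NEt to give 3-bromo-5-methoxy-4-(methoxymethoxy)benzaldehyde F1. Ethylene glycol with catalytic PPTS then gives 2-[3-bromo-5-methoxy-4-(methoxymethoxy)phenyl]-1,3-dioxolane F2. Coupling with BrZnCH2CO2Et under the conditions of step 1 gives ethyl 2-[5-(1,3-dioxolan-2-yl)-3-methoxy-2-(methoxymethoxy)phenyl]acetate F3, and LiOH in aqueous THF gives 2-[5-(1,3-dioxolan-2-yl)-3-methoxy-2-(methoxymethoxy)phenyl]acetic acid F4. Acylation of 5 as in step 3 gives (R)-4-benzyl-3-{2-[5-(1,3-dioxolan-2-yl)-3-methoxy-2-(methoxymethoxy)phenyl]acetyl}oxazolidin-2-one F5. The boron aldol with 8 as in step 4 gives (R)-4-benzyl-3-[(2R,3R)-3-(3,4-dimethoxyphenyl)-2-[5-(1,3-dioxolan-2-yl)-3-methoxy-2-(methoxymethoxy)phenyl]-3-hydroxypropanoyl]oxazolidin-2-one F6. LiBH4 gives (1R,2S)-1-(3,4-dimethoxyphenyl)-2-[5-(1,3-dioxolan-2-yl)-3-methoxy-2-(methoxymethoxy)phenyl]propane-1,3-diol F7. Aqueous HCl in THF at 40 °C then removes the methoxymethyl and acetal groups and lets the freed phenol capture the 3,4-dimethoxybenzylic cation. Ring closure should occur trans to the hydroxymethyl group on the auxiliary-set C3, giving 22.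

Step 7 (dichlorovinyl ether formation). What may go wrong: silyl transfer from the primary oxygen to the neighbouring potassium alkoxide, so that the wrong oxygen is vinylated, or slow addition of the hindered alkoxide. The fallback avoids any alkoxide; it sets out from 12 and comes back at 18. Acetic formic anhydride and pyridine convert 12 into (1R,2S)-1-(3,4-dimethoxyphenyl)-3-(triisopropylsilyloxy)-2-[4-(triisopropylsilyloxymethyl)furan-2-yl]propyl formate F8. Corey–Fuchs-type dibromo-olefination of the formate carbonyl (CBr4, PPh3, CH2Cl2) gives (1R,2S)-1-(3,4-dimethoxyphenyl)-3-(triisopropylsilyloxy)-2-[4-(triisopropylsilyloxymethyl)furan-2-yl]propyl 2,2-dibromovinyl ether F9. n-BuLi in THF at −78 °C (elimination and bromine–lithium exchange) followed by methanol then gives 18 through 17.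

Step 4 (syn-aldol). What may go wrong: retro-aldol equilibration with the electron-rich aldehyde or enolate epimerisation of the acidic furylacetyl unit, eroding the syn selectivity and the conversion. The fallback forms the C–C bond irreversibly by acylation and sets the carbinol centre by reduction; it sets out from 4 and comes back at 11. Acid 4 is attached, as in step 3, to (S)-4-benzyloxazolidin-2-one (O=C1N[C@@H](Cc2ccccc2)CO1) to give (S)-4-benzyl-3-{2-[4-(methoxycarbonyl)furan-2-yl]acetyl}oxazolidin-2-one F10. Its chelated lithium enolate (LDA, THF, −78 °C) is C-acylated by 3,4-dimethoxybenzoyl chloride (COc1ccc(C(Cl)=O)cc1OC) on the face away from the benzyl group. This should give (S)-4-benzyl-3-[(2R)-3-(3,4-dimethoxyphenyl)-2-[4-(methoxycarbonyl)furan-2-yl]-3-oxopropanoyl]oxazolidin-2-one F11. Chelation-controlled reduction with Zn(BH4)2 (CH2Cl2/Et2O, −20 °C) should give the syn alcohol (S)-4-benzyl-3-[(2S,3R)-3-(3,4-dimethoxyphenyl)-3-hydroxy-2-[4-(methoxycarbonyl)furan-2-yl]propanoyl]oxazolidin-2-one F12. LiBH4 as in step 5 converts F12 into 11.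

Further compounds
F1 | step 9 | 3-bromo-5-methoxy-4-(methoxymethoxy)benzaldehyde | COCOc1c(Br)cc(C=O)cc1OC
F2 | step 9 | 2-[3-bromo-5-methoxy-4-(methoxymethoxy)phenyl]-1,3-dioxolane | COCOc1c(Br)cc(C2OCCO2)cc1OC
F3 | step 9 | ethyl 2-[5-(1,3-dioxolan-2-yl)-3-methoxy-2-(methoxymethoxy)phenyl]acetate | CCOC(=O)Cc1cc(C2OCCO2)cc(OC)c1OCOC
F4 | step 9 | 2-[5-(1,3-dioxolan-2-yl)-3-methoxy-2-(methoxymethoxy)phenyl]acetic acid | OC(=O)Cc1cc(C2OCCO2)cc(OC)c1OCOC
F5 | step 9 | (R)-4-benzyl-3-{2-[5-(1,3-dioxolan-2-yl)-3-methoxy-2-(methoxymethoxy)phenyl]acetyl}oxazolidin-2-one | COCOc1c(OC)cc(C2OCCO2)cc1CC(=O)N3[C@H](Cc4ccccc4)COC3=O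
F6 | step 9 | (R)-4-benzyl-3-[(2R,3R)-3-(3,4-dimethoxyphenyl)-2-[5-(1,3-dioxolan-2-yl)-3-methoxy-2-(methoxymethoxy)phenyl]-3-hydroxypropanoyl]oxazolidin-2-one | COc1ccc([C@H](O)[C@H](C(=O)N2[C@H](Cc3ccccc3)COC2=O)c4cc(C5OCCO5)cc(OC)c4OCOC)cc1OC
F7 | step 9 | (1R,2S)-1-(3,4-dimethoxyphenyl)-2-[5-(1,3-dioxolan-2-yl)-3-methoxy-2-(methoxymethoxy)phenyl]propane-1,3-diol | COc1ccc([C@H](O)[C@H](CO)c2cc(C3OCCO3)cc(OC)c2OCOC)cc1OC
F8 | step 7 | (1R,2S)-1-(3,4-dimethoxyphenyl)-3-(triisopropylsilyloxy)-2-[4-(triisopropylsilyloxymethyl)furan-2-yl]propyl formate | COc1ccc([C@H](OC=O)[C@H](CO[Si](C(C)C)(C(C)C)C(C)C)c2cc(CO[Si](C(C)C)(C(C)C)C(C)C)co2)cc1OC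
F9 | step 7 | (1R,2S)-1-(3,4-dimethoxyphenyl)-3-(triisopropylsilyloxy)-2-[4-(triisopropylsilyloxymethyl)furan-2-yl]propyl 2,2-dibromovinyl ether | COc1ccc([C@H](OC=C(Br)Br)[C@H](CO[Si](C(C)C)(C(C)C)C(C)C)c2cc(CO[Si](C(C)C)(C(C)C)C(C)C)co2)cc1OC
F10 | step 4 | (S)-4-benzyl-3-{2-[4-(methoxycarbonyl)furan-2-yl]acetyl}oxazolidin-2-one | COC(=O)c1coc(CC(=O)N2[C@@H](Cc3ccccc3)COC2=O)c1
F11 | step 4 | (S)-4-benzyl-3-[(2R)-3-(3,4-dimethoxyphenyl)-2-[4-(methoxycarbonyl)furan-2-yl]-3-oxopropanoyl]oxazolidin-2-one | COc1ccc(C(=O)[C@H](C(=O)N2[C@@H](Cc3ccccc3)COC2=O)c4cc(C(=O)OC)co4)cc1OC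
F12 | step 4 | (S)-4-benzyl-3-[(2S,3R)-3-(3,4-dimethoxyphenyl)-3-hydroxy-2-[4-(methoxycarbonyl)furan-2-yl]propanoyl]oxazolidin-2-one | COc1ccc([C@H](O)[C@H](C(=O)N2[C@@H](Cc3ccccc3)COC2=O)c4cc(C(=O)OC)co4)cc1OC
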